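## The problem

The target is a spiro[5.5]undecane. Ring A (C1–C6) and ring B (C6–C11) share the quaternary carbon C6, which is bonded to a second quaternary carbon, C5 (gem-dimethyl), and to C1 with its exocyclic methylene. There are four stereocentres: C4 (R, secondary neopentyl bromide), C6 (S), C9 (R, tertiary bromide bearing a methyl group) and C10 (R, secondary chloride). The C9 bromine and C10 chlorine are trans, and the chlorine is trans to C5 across ring B. C9 and C10 are vicinal and can be set together, but they can influence C6 only through the conformation of ring B. C4 is insulated from all three by the quaternary carbons C5 and C6, so it needs reagent control. Ring B has bromine on the more substituted carbon, the reverse of what bromonium formation and chloride capture on a C9=C10 alkene gives, so the dihalide cannot simply be added to an alkene. Three groups are fragile: the tertiary bromide (ionisation, elimination, reduction by zinc-type metals), the C4 bromide (lost as a cyclopropane if a C1 ketone is enolised at C2 by excess base) and the exocyclic alkene next to C6 (isomerisation or rearrangement in protic acid). The enabling feature is that a C1 ketone makes C6 and then C2 nucleophilic in turn, while C5–C4–C3 is a latent bromonium ion at a tertiary carbon plus a primary terminus. The triad C6–C1–C2 and the triad C5–C4–C3 therefore match for a [3+3] closure of ring A onto a ring B that, with its C9 methyl and the C1–C2 acetyl unit, is the oxidised skeleton of limonene.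

## Retrosynthesis

**C1=CH2 (15 to 14).** The last bond cut is the exocyclic double bond, leading back to ketone 14. Putting the methylene on last keeps the acid-labile alkene out of every cation-forming step and leaves at C1 the carbonyl that ring construction needs. The forward reaction must methylenate a carbonyl flanked by the spiro carbon without base and without reducing the vicinal dihalide.

**C9–Br (14 to 13 to 12).** The C9–Br bond is exchanged for C9–O (alcohol 13, silyl ether 12). A tertiary bromide would not survive a Lewis acid or an amide base, whereas a tertiary silyl ether does. A trans chlorohydrin is also what epoxide chemistry delivers with the halogen on the correct, less substituted carbon. The forward step must replace oxygen by bromine with retention; the anti C10 chlorine is placed to bridge the cation and steer bromide to the face the oxygen left.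

**C5–C6 and C2–C3 (12 to 7 and 10, through 11).** Opening ring A at these two bonds removes a ring, the spiro centre and the contiguous quaternary pair at once. It leaves a ring B piece with two stereocentres (7) and a five-carbon piece with one (10). Cutting C5–C6 alone would require a tethered precursor made by enolate alkylation with the base-sensitive bromochloride. Cutting ring B instead would leave its dihalide to be installed on a finished skeleton. The forward reaction asks the tetrasubstituted silyl enol ether 7 to capture, at C6 and trans to the C10 chlorine, the bromonium ion released from the tertiary chloride of 10. The C2 methyl enolate of the resulting ketone 11 must then displace the C3 tosylate.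

**Ring B piece (7 back to 1).** Enol ether 7 is the more substituted enol derivative of methyl ketone 6, which comes from ozonolysis of the isopropenyl group of 5. Chlorohydrin 4 comes from trans-diaxial opening of epoxide 3 by chloride, and 3 from limonene 1 through bromohydrin 2. No C–C bond is formed in this branch; limonene supplies nine carbons and its tenth leaves as formaldehyde. The enantiomer matters. Diaxial opening puts chlorine trans and the tertiary oxygen cis to the isopropenyl group, so only (4S)-limonene gives the (1R,2R) chlorohydrin that maps onto (9R,10R). The (4R) enantiomer would give the mirror-image pair. The limonene stereocentre is a relay: it sets C9 and C10 and is then erased in 7.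

**Five-carbon piece (10 to 9 to 8).** Tosylate 10 is cut at C–Br and C–Cl back to prenol 8 through alcohol 9. Enantioselective bromochlorination of the allylic alcohol places bromine on C4 and chlorine on C5 and leaves the hydroxyl that becomes the C3 leaving group. The forward reaction must set C4 by catalyst control, since nothing else in the route can.

## Roads not taken

**Alternative 1:** Ring A is cut only at C5–C6 and ring B at C9–C10. The acyclic bromochloride A1, a tetrasubstituted allylsilane of defined geometry, is ionised in (CF3)2CHOH. C6 attacks the bromonium ion at C5, ring A closes and loss of silicon releases the C1 methylene, giving A2. Ring-closing metathesis of the two arms (second-generation Grubbs catalyst) would then give ring B as a C9=C10 cyclohexene.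
- Merits: the ring-forming event is precedented in kind, C6 follows stereospecifically from the alkene geometry through a chair, and the methylene appears without a hindered-ketone methylenation. In these three respects it is better than the chosen plan.
- Weak points: A1 needs a geometrically pure tetrasubstituted alkene whose two C6 substituents differ by little. After metathesis the ring B halogens must still be added to a trisubstituted alkene; direct bromochlorination puts chlorine on C9. The epoxide, chlorohydrin and bromide sequence would then run on a molecule carrying the acid-labile exocyclic alkene, with facial control only from the distant spiro centre.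
- Against its better precedent, the chosen plan sets C9 and C10 from limonene and performs the oxygen-to-bromine exchange before any alkene exists.

**Alternative 2:** Ring B is cut at C9–C10 and C7–C8. Ni(cod)2 with a chiral phosphine inserts 1-(trimethylsilyl)propyne into one acyl–CH2 bond of spiro cyclobutanone A3, expanding it to cyclohexenone A4.
- Merits: two C–C bonds and ring B in one catalytic step, with the C9 methyl and a C10 oxygen in place, and C6 set by the ligand. That is a firmer basis than the conformational preference the chosen plan relies on.
- Weak points: zerovalent nickel with a phosphine meets a secondary alkyl bromide and a 4-bromo ketone. The alkyne regiochemistry and the choice between the two acyl–CH2 bonds must both be controlled. Afterwards the silyl group must go, C10=O must become a chloride at a neopentyl-type carbon and C9 a tertiary bromide, so the hardest part of the target remains unsolved. A3 also needs its own synthesis on a brominated ring A.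
- The chosen plan is shorter to the full halogen pattern; it concedes catalyst control of C6.

**Alternative 3:** Ring B is cut at C6–C7 and C10–C11. Under KOH the dienolate of brominated cyclocitral A5 adds through C6 to methyl vinyl ketone and the methyl ketone condenses with the aldehyde carbon, giving spiro enone A6.
- Merits: ring B from cheap reagents in one operation, the methylene already present, and no unprecedented step. It is shorter to the bicyclic skeleton than the chosen plan.
- Weak points: hot hydroxide meets a bromide 1,3 to the dienolate carbon (cyclopropane closure or elimination). Enantiopure A5 needs its own asymmetric synthesis, and the face of the Michael addition is governed only by C4. A6 has oxygen at C9 but unsaturation at C10=C11, so methyl, tertiary bromide and secondary chloride must all be introduced by substrate control next to the acid-labile methylene.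
- The chosen plan sets against this brevity that three of the four stereocentres come from the chiral pool or a catalyst, with both ring B heteroatoms in place before the rings are joined.

Key step: step 8

## Route

Remark: atom labels C1–C11 are the spiro[5.5]undecane locants with the methylidene carbon on C1 (ring A = C1–C6, ring B = C6–C11), and the fragments carry the same labels before they are joined.

Remark: the Schiff base ligand of step 6 is a catalyst made by condensing a salicylaldehyde with a chiral amino alcohol; its preparation is not counted as a step.

Step 1
Reactants: 1 (S)-(−)-limonene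
Product: 3 (1R,4S,6S)-1-methyl-4-(prop-1-en-2-yl)-7-oxabicyclo[4.1.0]heptane (trans-limonene 1,2-oxide; epoxide oxygen and isopropenyl on the same face), via bromohydrin 2 (not isolated)
Conditions: NBS, acetone/H2O, 0 °C; then aq. NaOH, 0 °C → rt
Reagents that add atoms: water, O
Why: Bromohydrin formation and Williamson closure: NBS attacks the more electron-rich ring alkene, water opens the bromonium ion at the tertiary carbon in the trans-diaxial (Fürst–Plattner) sense with the isopropenyl group equatorial to give only bromohydrin 2, and hydroxide closes the epoxide with inversion at the bromide carbon, so the oxygen of 3 ends cis to the isopropenyl group.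

Step 2
Reactants: 3 (1R,4S,6S)-1-methyl-4-(prop-1-en-2-yl)-7-oxabicyclo[4.1.0]heptane
Product: 4 (1R,2R,4S)-2-chloro-1-methyl-4-(prop-1-en-2-yl)cyclohexan-1-ol
Conditions: LiCl, AcOH, THF, rt
Reagents that add atoms: lithium chloride, [Li+].[Cl-]
Why: Acid-assisted epoxide opening by chloride under the Fürst–Plattner rule: only attack at the secondary carbon gives a chair-like trans-diaxial transition state with the isopropenyl group equatorial, so chloride enters there with inversion (future C10) and the tertiary oxygen keeps its configuration (future C9).

Step 3
Reactants: 4 (1R,2R,4S)-2-chloro-1-methyl-4-(prop-1-en-2-yl)cyclohexan-1-ol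
Product: 5 triethyl{[(1R,2R,4S)-2-chloro-1-methyl-4-(prop-1-en-2-yl)cyclohexyl]oxy}silane
Conditions: Et3SiOTf, 2,6-lutidine, CH2Cl2, −78 → 0 °C
Reagents that add atoms: triethylsilyl trifluoromethanesulfonate, CC[Si](CC)(CC)OS(=O)(=O)C(F)(F)F
Why: Silylation of a hindered tertiary alcohol with a silyl triflate and a non-nucleophilic base; the ether removes the alkoxide that would re-close the epoxide under the base of step 8 and should tolerate enol silylation and ZnCl2.

Step 4
Reactants: 5 triethyl{[(1R,2R,4S)-2-chloro-1-methyl-4-(prop-1-en-2-yl)cyclohexyl]oxy}silane
Product: 6 1-[(1S,3R,4R)-3-chloro-4-methyl-4-(triethylsilyloxy)cyclohexyl]ethan-1-one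
Conditions: O3, CH2Cl2, −78 °C; then Me2S, −78 °C → rt
Reagents that add atoms: ozone, [O-][O+]=O
Why: Ozonolysis with reductive work-up cleaves the only alkene to the methyl ketone, which puts C1 and C2 in place without touching a stereocentre.

Step 5
Reactants: 6 1-[(1S,3R,4R)-3-chloro-4-methyl-4-(triethylsilyloxy)cyclohexyl]ethan-1-one
Product: 7 triethyl({(1R,2R)-2-chloro-1-methyl-4-[1-(trimethylsilyloxy)ethylidene]cyclohexyl}oxy)silane (E/Z mixture)
Conditions: Me3SiCl, NaI, Et3N, MeCN, rt; pentane extraction
Reagents that add atoms: chlorotrimethylsilane, C[Si](C)(C)Cl
Why: Equilibrating enol silylation (Me3SiI formed in the flask, Et3N) should give the thermodynamically preferred, more substituted enol ether exocyclic to ring B; the limonene stereocentre is deliberately erased and the double-bond geometry is irrelevant because C6 becomes sp3 in step 8.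

Step 6
Reactants: 8 prenol (3-methylbut-2-en-1-ol)
Product: 9 (2R)-2-bromo-3-chloro-3-methylbutan-1-ol
Conditions: NBS, ClTi(OiPr)3, chiral tridentate Schiff base ligand (20 mol%), hexanes, −20 °C
Reagents that add atoms: N-bromosuccinimide, O=C1CCC(=O)N1Br; chlorotitanium triisopropoxide, CC(C)O[Ti](Cl)(OC(C)C)OC(C)C
Why: Catalytic enantioselective bromochlorination of an allylic alcohol: alkoxide and chloride are bound to tetravalent titanium carrying the chiral ligand, NBS delivers bromine to C4 on the alkene face chosen by the ligand and chloride is transferred anti to the tertiary carbon C5, so the (R) centre is set by the catalyst (the ligand enantiomer giving (R) is used).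

Step 7
Reactants: 9 (2R)-2-bromo-3-chloro-3-methylbutan-1-ol
Product: 10 (2R)-2-bromo-3-chloro-3-methylbutyl 4-methylbenzenesulfonate
Conditions: TsCl, pyridine, CH2Cl2, 0 °C
Reagents that add atoms: p-toluenesulfonyl chloride, Cc1ccc(cc1)S(Cl)(=O)=O
Why: Sulfonylation of the primary alcohol under weakly basic conditions leaves the vicinal bromochloride and its stereocentre untouched and makes C3 the electrophile for ring closure.

Step 8
Reactants: 7 triethyl({(1R,2R)-2-chloro-1-methyl-4-[1-(trimethylsilyloxy)ethylidene]cyclohexyl}oxy)silane; 10 (2R)-2-bromo-3-chloro-3-methylbutyl 4-methylbenzenesulfonate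
Product: 12 (4R,6R,9R,10R)-4-bromo-10-chloro-5,5,9-trimethyl-9-(triethylsilyloxy)spiro[5.5]undecan-1-one, via open-chain keto tosylate 11 (not isolated)
Conditions: ZnCl2 (10 mol%, Et2O solution), CH2Cl2, −40 °C → rt; pentane, filtration under argon, evaporation (removes Me3SiCl); THF, LiN(SiMe3)2 (1.0 equiv), −78 → 0 °C
Reagents that add atoms: none
Why: Proposed new method: ZnCl2 should abstract the tertiary chloride of 10 with help from the anti-periplanar bromine, and the bromonium ion should be opened at its tertiary carbon C5 by C6 of enol ether 7 (loss of Me3SiCl) anti to bromine, so that C4 is untouched (its descriptor in 11 changes to S only by priority) and the C5–C6 bond joins two quaternary carbons; the closest known reactions are the Lewis acid-mediated α-tert-alkylation of silyl enol ethers with tertiary alkyl chlorides and the ionisation of enantioenriched vicinal bromochlorides to bromonium ions captured by tetrasubstituted alkenes, but intermolecular capture of such an ion by a silyl enol ether is not known. Once C6 is quaternary the only enolisable position of 11 is the C2 methyl group, so LiN(SiMe3)2 should give a single lithium enolate that closes ring A by displacing the primary C3 tosylate, a 6-(enolendo)-exo-tet ketone enolate cycloalkylation helped by the gem-dimethyl group and the quaternary C6 in the tether. The new stereocentre C6 is set in the first stage by ring B: in the chair that keeps the C9 methyl equatorial, the silyloxy group and the C10 chlorine are trans-diaxial (the chlorine has only one syn-axial hydrogen because C6 is trigonal), the axial chlorine shields the axial face of the enol ether, and the bulky electrophile should enter equatorially, trans to chlorine, which is (6R) in 12. The ring closure needs C- over O-alkylation and tosylate over bromide displacement: a lithium enolate in THF favours carbon, attack of C2 on the neopentyl C4 bromide would be a disfavoured 5-(enolendo)-exo-tet closure, and base is held to one equivalent because 12 is a 4-bromo ketone that a second deprotonation at C2 would turn into a cyclopropane.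

Step 9
Reactants: 12 (4R,6R,9R,10R)-4-bromo-10-chloro-5,5,9-trimethyl-9-(triethylsilyloxy)spiro[5.5]undecan-1-one
Product: 13 (4R,6R,9R,10R)-4-bromo-10-chloro-9-hydroxy-5,5,9-trimethylspiro[5.5]undecan-1-one
Conditions: HF·pyridine, THF, 0 °C → rt
Reagents that add atoms: none
Why: Acidic fluoride cleavage of the triethylsilyl ether; a basic fluoride source is avoided because the free alkoxide would displace the trans chloride and form the epoxide.

Step 10
Reactants: 13 (4R,6R,9R,10R)-4-bromo-10-chloro-9-hydroxy-5,5,9-trimethylspiro[5.5]undecan-1-one
Product: 14 (4R,6R,9R,10R)-4,9-dibromo-10-chloro-5,5,9-trimethylspiro[5.5]undecan-1-one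
Conditions: Me3SiBr, CH2Cl2, −20 → 0 °C
Reagents that add atoms: bromotrimethylsilane, C[Si](C)(C)Br
Why: Substitution of a tertiary alcohol with neighbouring-group participation: O-silylation and HBr formed in the flask make the hydroxyl a leaving group, the anti-periplanar C10 chlorine bridges the cation from the lower face (chloronium ion), and bromide opens it at the more substituted carbon C9 from the upper face, so bromine should replace oxygen with retention and stay trans to chlorine.

Step 11
Reactants: 14 (4R,6R,9R,10R)-4,9-dibromo-10-chloro-5,5,9-trimethylspiro[5.5]undecan-1-one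
Product: 15 (4R,6S,9R,10R)-4,9-dibromo-10-chloro-5,5,9-trimethyl-1-methylidenespiro[5.5]undecane
Conditions: Cp2TiMe2, toluene, 65 °C, dark
Reagents that add atoms: dimethyltitanocene, C[Ti](C)(C1C=CC=C1)C1C=CC=C1
Why: Petasis methylenation: thermolysis of Cp2TiMe2 gives Cp2Ti=CH2, which converts the hindered C1 ketone into the exocyclic alkene through an oxatitanacyclobutane; the reagent is not basic, so the ketone is not enolised (no cyclopropane from the C4 bromide) and the tertiary bromide is not eliminated, as a phosphorus ylide would risk; C6 changes to S by priority only.

## Compound list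

1 | (S)-(−)-limonene, (4S)-1-methyl-4-(prop-1-en-2-yl)cyclohex-1-ene | CC1=CC[C@H](CC1)C(C)=C | starting material
2 | (1R,2R,4S)-2-bromo-1-methyl-4-(prop-1-en-2-yl)cyclohexan-1-ol | CC(=C)[C@H]1CC[C@@](C)(O)[C@H](Br)C1 | intermediate
3 | (1R,4S,6S)-1-methyl-4-(prop-1-en-2-yl)-7-oxabicyclo[4.1.0]heptane | CC(=C)[C@H]1CC[C@@]2(C)O[C@H]2C1 | intermediate
4 | (1R,2R,4S)-2-chloro-1-methyl-4-(prop-1-en-2-yl)cyclohexan-1-ol | CC(=C)[C@H]1CC[C@@](C)(O)[C@H](Cl)C1 | intermediate
5 | triethyl{[(1R,2R,4S)-2-chloro-1-methyl-4-(prop-1-en-2-yl)cyclohexyl]oxy}silane | CC(=C)[C@H]1CC[C@@](C)(O[Si](CC)(CC)CC)[C@H](Cl)C1 | intermediate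
6 | 1-[(1S,3R,4R)-3-chloro-4-methyl-4-(triethylsilyloxy)cyclohexyl]ethan-1-one | CC(=O)[C@H]1CC[C@@](C)(O[Si](CC)(CC)CC)[C@H](Cl)C1 | intermediate
7 | triethyl({(1R,2R)-2-chloro-1-methyl-4-[1-(trimethylsilyloxy)ethylidene]cyclohexyl}oxy)silane (E/Z mixture) | CC(O[Si](C)(C)C)=C1CC[C@@](C)(O[Si](CC)(CC)CC)[C@H](Cl)C1 | intermediate
8 | prenol, 3-methylbut-2-en-1-ol | CC(C)=CCO | starting material
9 | (2R)-2-bromo-3-chloro-3-methylbutan-1-ol | OC[C@@H](Br)C(C)(C)Cl | intermediate
10 | (2R)-2-bromo-3-chloro-3-methylbutyl 4-methylbenzenesulfonate | Cc1ccc(cc1)S(=O)(=O)OC[C@@H](Br)C(C)(C)Cl | intermediate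
11 | (2S)-3-[(1R,3R,4R)-1-acetyl-3-chloro-4-methyl-4-(triethylsilyloxy)cyclohexyl]-2-bromo-3-methylbutyl 4-methylbenzenesulfonate | CC(=O)[C@]1(C(C)(C)[C@H](Br)COS(=O)(=O)c2ccc(C)cc2)CC[C@@](C)(O[Si](CC)(CC)CC)[C@H](Cl)C1 | intermediate
12 | (4R,6R,9R,10R)-4-bromo-10-chloro-5,5,9-trimethyl-9-(triethylsilyloxy)spiro[5.5]undecan-1-one | O=C1CC[C@@H](Br)C(C)(C)[C@]12CC[C@@](C)(O[Si](CC)(CC)CC)[C@H](Cl)C2 | intermediate
13 | (4R,6R,9R,10R)-4-bromo-10-chloro-9-hydroxy-5,5,9-trimethylspiro[5.5]undecan-1-one | O=C1CC[C@@H](Br)C(C)(C)[C@]12CC[C@@](C)(O)[C@H](Cl)C2 | intermediate
14 | (4R,6R,9R,10R)-4,9-dibromo-10-chloro-5,5,9-trimethylspiro[5.5]undecan-1-one | O=C1CC[C@@H](Br)C(C)(C)[C@]12CC[C@@](C)(Br)[C@H](Cl)C2 | intermediate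
15 | (4R,6S,9R,10R)-4,9-dibromo-10-chloro-5,5,9-trimethyl-1-methylidenespiro[5.5]undecane | C=C1CC[C@@H](Br)C(C)(C)[C@]12CC[C@@](C)(Br)[C@H](Cl)C2 | target

## Step count and least certain steps

Total: 11 steps. Longest linear sequence: 9 steps (steps 1–5 and 8–11 from limonene); the prenol branch adds 2 steps before the union.

**Step 8 (key step).**
- Most likely failure: joining two quaternary carbons intermolecularly may be slower than loss of the bromonium ion by elimination or than protodesilylation of 7.
- Facial selectivity at C6 depends on how strongly ring B prefers the diaxial chair.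
- In the second stage, proton exchange between the open-chain enolate and the product could start cyclopropane formation, and O-alkylation could compete.
- Fallback, from 6 and 9 back to 12: the order of bond formation is reversed so that the bromonium ion is captured intramolecularly. Each operation is of a known type. Alcohol 9 is converted with Tf2O and 2,6-lutidine into (2R)-2-bromo-3-chloro-3-methylbutyl trifluoromethanesulfonate F1. The kinetic C2 enolate of 6 (LiN(iPr)2, THF, −78 °C) is alkylated with F1 to give (4R)-4-bromo-5-chloro-1-[(1S,3R,4R)-3-chloro-4-methyl-4-(triethylsilyloxy)cyclohexyl]-5-methylhexan-1-one F2, which already holds the C2–C3 bond. Equilibrating enol silylation as in step 5 gives the tetrasubstituted trimethylsilyl enol ether F3. Ionisation of F3 in (CF3)2CHOH lets C6 open the bromonium ion at C5 through a six-membered chair, which should give 12 with the same facial argument.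

**Step 10.**
- Most likely failure: the β-chloro tertiary cation may be only weakly bridged, so bromide could enter from both faces (loss of configuration at C9), and proton loss to allylic chlorides could compete.
- Fallback, from 13 back to 14: the oxygen is removed first and HBr is then added. Anti elimination with SOCl2 and pyridine at 0 °C should give (4R,6R,10R)-4-bromo-10-chloro-5,5,9-trimethylspiro[5.5]undec-8-en-1-one F4 together with its exocyclic isomer (4R,6R,10R)-4-bromo-10-chloro-5,5-dimethyl-9-methylidenespiro[5.5]undecan-1-one F5. Markovnikov addition of HBr to the mixture in CH2Cl2 at −78 °C then places bromine on C9 by kinetic axial attack anti to the C10 chlorine, without oxygen nucleophiles competing for the cation.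

**Step 11.**
- Most likely failure: slow reaction at the carbonyl next to the spiro carbon, allowing thermal elimination of the tertiary bromide or reduction of the vicinal dihalide by low-valent titanium from reagent decomposition.
- Fallback, from 14 to 15: Peterson olefination. Me3SiCH2Li with CeCl3 in THF at −78 °C adds to the hindered, enolisable ketone to give (4R,6R,9R,10R)-4,9-dibromo-10-chloro-5,5,9-trimethyl-1-[(trimethylsilyl)methyl]spiro[5.5]undecan-1-ol F6. F6 eliminates under acid (HF·pyridine) to the exocyclic alkene only.

**Step 5.**
- Most likely failure: incomplete regioselectivity toward the tetrasubstituted enol ether, with a terminal isomer that is hard to remove from a hydrolytically labile product; partial loss of the tertiary silyl ether to Me3SiI is also possible.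
- Fallback, from 6 to 7: the regiochemistry is fixed in an isolable compound. Isopropenyl acetate with catalytic TsOH converts 6 into 1-[(3R,4R)-3-chloro-4-methyl-4-(triethylsilyloxy)cyclohexylidene]ethyl acetate F7, which can be chromatographed free of its terminal isomer. MeLi (2 equiv, THF, −78 °C) cleaves it to the regiodefined lithium enolate, which is silylated in the flask with Me3SiCl. The acid in the first operation is the weak point of this fallback for the silyl ether.

Further compounds

F1 | step 8 | (2R)-2-bromo-3-chloro-3-methylbutyl trifluoromethanesulfonate | O=S(=O)(OC[C@@H](Br)C(C)(C)Cl)C(F)(F)F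
F2 | step 8 | (4R)-4-bromo-5-chloro-1-[(1S,3R,4R)-3-chloro-4-methyl-4-(triethylsilyloxy)cyclohexyl]-5-methylhexan-1-one | O=C(CC[C@@H](Br)C(C)(C)Cl)[C@H]1CC[C@@](C)(O[Si](CC)(CC)CC)[C@H](Cl)C1
F3 | step 8 | triethyl({(1R,2R)-4-[(4R)-4-bromo-5-chloro-5-methyl-1-(trimethylsilyloxy)hexylidene]-2-chloro-1-methylcyclohexyl}oxy)silane | C[Si](C)(C)OC(CC[C@@H](Br)C(C)(C)Cl)=C1CC[C@@](C)(O[Si](CC)(CC)CC)[C@H](Cl)C1
F4 | step 10 | (4R,6R,10R)-4-bromo-10-chloro-5,5,9-trimethylspiro[5.5]undec-8-en-1-one | O=C1CC[C@@H](Br)C(C)(C)[C@]12CC=C(C)[C@H](Cl)C2
F5 | step 10 | (4R,6R,10R)-4-bromo-10-chloro-5,5-dimethyl-9-methylidenespiro[5.5]undecan-1-one | O=C1CC[C@@H](Br)C(C)(C)[C@]12CCC(=C)[C@H](Cl)C2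
F6 | step 11 | (4R,6R,9R,10R)-4,9-dibromo-10-chloro-5,5,9-trimethyl-1-[(trimethylsilyl)methyl]spiro[5.5]undecan-1-ol (either configuration at C1) | C[Si](C)(C)CC1(O)CC[C@@H](Br)C(C)(C)[C@]12CC[C@@](C)(Br)[C@H](Cl)C2
F7 | step 5 | 1-[(3R,4R)-3-chloro-4-methyl-4-(triethylsilyloxy)cyclohexylidene]ethyl acetate | CC(OC(C)=O)=C1CC[C@@](C)(O[Si](CC)(CC)CC)[C@H](Cl)C1
A1 | alternative 1 | {(2Z)-2-[(3R)-3-bromo-4-chloro-4-methylpentyl]-6-methyl-3-(prop-2-en-1-yl)hepta-2,6-dien-1-yl}trimethylsilane | C[Si](C)(C)C/C(CC[C@@H](Br)C(C)(C)Cl)=C(\CC=C)CCC(C)=C
A2 | alternative 1 | (1R,3S)-1-bromo-2,2-dimethyl-4-methylidene-3-(3-methylbut-3-en-1-yl)-3-(prop-2-en-1-yl)cyclohexane | C=C1CC[C@@H](Br)C(C)(C)[C@]1(CC=C)CCC(C)=C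
A3 | alternative 2 | (8R)-8-bromo-9,9-dimethylspiro[3.5]nonane-2,5-dione | O=C1CC[C@@H](Br)C(C)(C)C12CC(=O)C2
A4 | alternative 2 | (4R,6S)-4-bromo-5,5,9-trimethyl-8-(trimethylsilyl)spiro[5.5]undec-8-ene-1,10-dione | O=C1CC[C@@H](Br)C(C)(C)[C@]12CC([Si](C)(C)C)=C(C)C(=O)C2
A5 | alternative 3 | (5R)-5-bromo-2,6,6-trimethylcyclohex-1-ene-1-carbaldehyde | CC1=C(C=O)C(C)(C)[C@H](Br)CC1
A6 | alternative 3 | (4R,6S)-4-bromo-5,5-dimethyl-1-methylidenespiro[5.5]undec-10-en-9-one | C=C1CC[C@@H](Br)C(C)(C)[C@]12CCC(=O)C=C2
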